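**Retrosynthetic overview**

1. The target comes from its 5,7-bis(MOM) 5'',7''-dibenzyl ether by one Lewis-acid deprotection that leaves both anisyl methyl ethers.
2. Key disconnection, ring C of unit 1 (the 6-linked flavone; unit 2 is the 8-linked flavone): in ring A of unit 1 the adjacent carbons C8a and C4a carry O1 and the C4 acyl group, with oxygenated C5 beside C4a and C8–H beside C8a. This is the pattern of a 3-alkoxybenzyne taking up oxygen at C8a and acyl at C4a from 3-(4-methoxyphenyl)propiolic acid, after which O1–C2 closes the pyranone.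
3. The aryne comes from an ortho-silylaryl triflate. Its C–Si bond is set by carbamate-directed ortho-lithiation on the simple phloroglucinol ring before the biaryl exists, because a flavone would not survive the alkyllithium.
4. The C6–C8'' biaryl bond is made by Negishi coupling of this silylated ring, metalated between its two MOM ethers, with 8-iodo-5,7-dibenzyloxy-4'-methoxyflavone. The iodoflavone comes from phloroacetophenone by benzylation, iodination, Claisen–Schmidt condensation and I2/DMSO closure; benzyl is used on unit 2 because MOM would not survive that closure.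
5. Ring order: ring C of unit 2, then the biaryl bond, then ring C of unit 1 last.

Key step: step 13

Assumption: the target SMILES defines no configuration for the hindered C6–C8'' axis, so the route is planned to give the compound as the racemate about this axis.

**Route**

Step 1
Reactants: 1 2,4,6-trihydroxyacetophenone
Product: 2 1-[4,6-bis(benzyloxy)-2-hydroxyphenyl]ethan-1-one
Conditions: BnBr (2.05 equiv), K2CO3, DMF, rt
Reagents that add atoms: benzyl bromide, BrCc1ccccc1
Why: Williamson ether synthesis; the 4-OH and one of the two equivalent ortho-OH groups are alkylated, while the remaining ortho-OH is hydrogen-bonded to the acetyl carbonyl and should stay free.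

Step 2
Reactants: 2 1-[4,6-bis(benzyloxy)-2-hydroxyphenyl]ethan-1-one
Product: 3 1-[4,6-bis(benzyloxy)-2-hydroxy-3-iodophenyl]ethan-1-one
Conditions: NIS (1.05 equiv), TsOH (cat.), MeCN, 0 °C to rt
Reagents that add atoms: N-iodosuccinimide, O=C1CCC(=O)N1I
Why: Electrophilic aromatic iodination of a strongly activated phenol; C3, ortho to the free hydroxyl and less crowded than C5 between the two benzyl ethers, should be attacked, as is usual for 2-hydroxy-4,6-dialkoxyacetophenones.

Step 3
Reactants: 3 1-[4,6-bis(benzyloxy)-2-hydroxy-3-iodophenyl]ethan-1-one; 4 4-methoxybenzaldehyde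
Product: 5 (E)-1-[4,6-bis(benzyloxy)-2-hydroxy-3-iodophenyl]-3-(4-methoxyphenyl)prop-2-en-1-one
Conditions: KOH (50% aq.), EtOH, rt
Reagents that add atoms: none
Why: Claisen–Schmidt aldol condensation; E1cB dehydration should give the conjugated E-enone, and the aryl iodide and benzyl ethers are inert to aqueous KOH.

Step 4
Reactants: 5 (E)-1-[4,6-bis(benzyloxy)-2-hydroxy-3-iodophenyl]-3-(4-methoxyphenyl)prop-2-en-1-one
Product: 6 5,7-bis(benzyloxy)-8-iodo-2-(4-methoxyphenyl)-4H-chromen-4-one
Conditions: I2 (10 mol%), DMSO, 120 °C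
Reagents that add atoms: none
Why: Iodine-catalysed oxidative cyclisation of a 2'-hydroxychalcone to the flavone with DMSO as terminal oxidant; benzyl ethers and the aryl iodide should survive, and the iodine ortho to the cyclising hydroxyl ends up at C8.

Step 5
Reactants: 7 phloroglucinol
Product: 8 3,5-bis(methoxymethoxy)phenol
Conditions: MOMCl (2.0 equiv), i-Pr2NEt, DMF, 0 °C to rt; chromatography
Reagents that add atoms: chloromethyl methyl ether, COCCl
Why: Base-mediated O-alkylation of a phenol; the three hydroxyls are equivalent, so two equivalents of MOMCl should give the bis-ether as the main part of a statistical mixture, from which it is separated and the mono- and tris-ethers recycled.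

Step 6
Reactants: 8 3,5-bis(methoxymethoxy)phenol
Product: 9 3,5-bis(methoxymethoxy)phenyl N,N-diethylcarbamate
Conditions: ClCONEt2, K2CO3, MeCN, reflux
Reagents that add atoms: N,N-diethylcarbamoyl chloride, CCN(CC)C(Cl)=O
Why: O-carbamoylation of the phenoxide installs the strongest oxygen-based directing group for the metalation that follows.

Step 7
Reactants: 9 3,5-bis(methoxymethoxy)phenyl N,N-diethylcarbamate
Product: 11 3,5-bis(methoxymethoxy)-2-(trimethylsilyl)phenyl N,N-diethylcarbamate, via 2-lithio carbamate 10 (not isolated)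
Conditions: s-BuLi (1.1 equiv), TMEDA, THF, −78 °C; then Me3SiCl, −78 °C to rt
Reagents that add atoms: chlorotrimethylsilane, C[Si](C)(C)Cl
Why: Directed ortho-metalation; the O-carbamate and the neighbouring MOM ether should direct s-BuLi cooperatively to the carbon between them, in preference to the carbon between the two weaker MOM directors, and at −78 °C the aryllithium is silylated before any anionic ortho-Fries shift.

Step 8
Reactants: 11 3,5-bis(methoxymethoxy)-2-(trimethylsilyl)phenyl N,N-diethylcarbamate
Product: 12 3,5-bis(methoxymethoxy)-2-(trimethylsilyl)phenol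
Conditions: LiAlH4, THF, 0 °C to reflux; aqueous work-up
Reagents that add atoms: none
Why: Reductive cleavage of an aryl O-carbamate (hydride attack at the carbamoyl carbon expels the phenoxide); the aryl–silicon bond and the MOM acetals are inert to hydride.

Step 9
Reactants: 12 3,5-bis(methoxymethoxy)-2-(trimethylsilyl)phenol
Product: 13 [3,5-bis(methoxymethoxy)-2-(trimethylsilyl)phenoxy]tri(propan-2-yl)silane
Conditions: i-Pr3SiCl, imidazole, DMF, rt
Reagents that add atoms: chlorotri(propan-2-yl)silane, CC(C)[Si](Cl)(C(C)C)C(C)C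
Why: Silylation of the phenol; the bulky, non-coordinating TIPS ether withstands n-BuLi and does not direct metalation, so the next lithiation is left to the two MOM ethers.

Step 10
Reactants: 13 [3,5-bis(methoxymethoxy)-2-(trimethylsilyl)phenoxy]tri(propan-2-yl)silane; 6 5,7-bis(benzyloxy)-8-iodo-2-(4-methoxyphenyl)-4H-chromen-4-one
Product: 16 5,7-bis(benzyloxy)-8-[2,6-bis(methoxymethoxy)-4-(triisopropylsilyloxy)-3-(trimethylsilyl)phenyl]-2-(4-methoxyphenyl)-4H-chromen-4-one, via aryllithium 14 (not isolated), via arylzinc chloride 15 (not isolated)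
Conditions: 13 (1.5 equiv), n-BuLi, THF, 0 °C; ZnCl2, 0 °C to rt; then 6, Pd2(dba)3 (cat.), RuPhos, THF/NMP, 70 °C
Reagents that add atoms: none
Why: Directed ortho-metalation at the only carbon flanked by two MOM ethers, transmetalation to zinc and Negishi cross-coupling; the arylzinc tolerates the flavone carbonyl, and zerovalent palladium with RuPhos is a known catalyst for tetra-ortho-substituted biaryls from 2,6-dialkoxyarylzinc halides.

Step 11
Reactants: 16 5,7-bis(benzyloxy)-8-[2,6-bis(methoxymethoxy)-4-(triisopropylsilyloxy)-3-(trimethylsilyl)phenyl]-2-(4-methoxyphenyl)-4H-chromen-4-one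
Product: 17 5,7-bis(benzyloxy)-8-[4-hydroxy-2,6-bis(methoxymethoxy)-3-(trimethylsilyl)phenyl]-2-(4-methoxyphenyl)-4H-chromen-4-one
Conditions: Bu4NF (1.1 equiv), AcOH (1.1 equiv), THF, 0 °C
Reagents that add atoms: none
Why: Fluoride cleavage of the aryl silyl ether; the Si–O bond is far more labile than the aryl C–SiMe3 bond, which has no leaving group beside it yet, and the acetic acid buffer keeps the medium near neutral for the flavone.

Step 12
Reactants: 17 5,7-bis(benzyloxy)-8-[4-hydroxy-2,6-bis(methoxymethoxy)-3-(trimethylsilyl)phenyl]-2-(4-methoxyphenyl)-4H-chromen-4-one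
Product: 18 4-[5,7-bis(benzyloxy)-2-(4-methoxyphenyl)-4-oxo-4H-chromen-8-yl]-3,5-bis(methoxymethoxy)-2-(trimethylsilyl)phenyl trifluoromethanesulfonate
Conditions: PhNTf2 (1.3 equiv), DBU, MeCN, rt
Reagents that add atoms: N-phenylbis(trifluoromethanesulfonimide), O=S(=O)(N(c1ccccc1)S(=O)(=O)C(F)(F)F)C(F)(F)F
Why: Triflation of the phenoxide with a mild triflyl donor, the usual last step in making ortho-silylaryl triflates; the reagent should leave the pyranone carbonyl and the acetals alone.

Step 13
Reactants: 18 4-[5,7-bis(benzyloxy)-2-(4-methoxyphenyl)-4-oxo-4H-chromen-8-yl]-3,5-bis(methoxymethoxy)-2-(trimethylsilyl)phenyl trifluoromethanesulfonate; 19 3-(4-methoxyphenyl)propiolic acid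
Product: 22 5'',7''-bis(benzyloxy)-5,7-bis(methoxymethoxy)-4',4'''-dimethoxy-6,8''-biflavone, via aryne 20 (not isolated), via hydroxyaryl ynone 21 (not isolated)
Conditions: 19 (2 equiv), CsF (5 equiv), THF, 125 °C, sealed tube
Reagents that add atoms: none
Why: Fluoride attacks silicon and triflate leaves to give aryne 20 across C4a–C8a; the cesium carboxylate of 19 adds through oxygen to C8a, the aryl anion formed at C4a attacks the ester carbonyl through a four-membered transition structure, and its opening shifts the acyl group from oxygen to carbon to give the phenoxide of ynone 21 (net insertion of the aryne into the C–O bond of the acid). The closest known reaction type is the CsF-mediated C–O insertion of arynes into carboxylic acids to give ortho-hydroxyaryl ketones, which with arylpropiolic acids runs on to flavones. Ring C of unit 1 closes by 6-endo-dig oxa-Michael addition of the C8a phenoxide to the ynone (O1–C2 bond), which should be favoured over 5-exo-dig closure to the aurone under basic, equilibrating conditions because it gives the conjugated 4-pyranone. No stereocenter is formed. The step needs oxygen at C8a and acyl at C4a: the electron-withdrawing C5 MOM-oxy group beside the triple bond stabilises the developing carbanion at C4a, so the nucleophile should attack the distal carbon C8a, which has only C8–H beside it, and because ring A of unit 1 was symmetric about the biaryl axis before silylation only one precursor is possible. The near-neutral fluoride conditions should spare the unit 2 flavone, the benzyl ethers and the MOM acetals.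

Step 14
Reactants: 22 5'',7''-bis(benzyloxy)-5,7-bis(methoxymethoxy)-4',4'''-dimethoxy-6,8''-biflavone
Product: 23 5,7,5'',7''-tetrahydroxy-4',4'''-dimethoxy-6,8''-biflavone (CNP0226117.0)
Conditions: BCl3, C6HMe5, CH2Cl2, −78 to −20 °C; then MeOH
Reagents that add atoms: none
Why: Lewis-acid cleavage of the benzyl ethers and MOM acetals with pentamethylbenzene as a non-basic benzyl-cation scavenger; at low temperature BCl3 does not cleave unactivated anisyl methyl ethers, so the four hydroxyls should be freed while both OMe groups stay.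

**Compound list**

1 | 2,4,6-trihydroxyacetophenone | CC(=O)c1c(O)cc(O)cc1O | starting material
2 | 1-[4,6-bis(benzyloxy)-2-hydroxyphenyl]ethan-1-one | CC(=O)c1c(O)cc(OCc2ccccc2)cc1OCc1ccccc1 | intermediate
3 | 1-[4,6-bis(benzyloxy)-2-hydroxy-3-iodophenyl]ethan-1-one | CC(=O)c1c(O)c(I)c(OCc2ccccc2)cc1OCc1ccccc1 | intermediate
4 | 4-methoxybenzaldehyde | COc1ccc(C=O)cc1 | starting material
5 | (E)-1-[4,6-bis(benzyloxy)-2-hydroxy-3-iodophenyl]-3-(4-methoxyphenyl)prop-2-en-1-one | COc1ccc(/C=C/C(=O)c2c(O)c(I)c(OCc3ccccc3)cc2OCc2ccccc2)cc1 | intermediate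
6 | 5,7-bis(benzyloxy)-8-iodo-2-(4-methoxyphenyl)-4H-chromen-4-one | COc1ccc(-c2cc(=O)c3c(OCc4ccccc4)cc(OCc4ccccc4)c(I)c3o2)cc1 | intermediate
7 | phloroglucinol | Oc1cc(O)cc(O)c1 | starting material
8 | 3,5-bis(methoxymethoxy)phenol | COCOc1cc(O)cc(OCOC)c1 | intermediate
9 | 3,5-bis(methoxymethoxy)phenyl N,N-diethylcarbamate | CCN(CC)C(=O)Oc1cc(OCOC)cc(OCOC)c1 | intermediate
10 | [2-(diethylcarbamoyloxy)-4,6-bis(methoxymethoxy)phenyl]lithium | CCN(CC)C(=O)Oc1cc(OCOC)cc(OCOC)c1[Li] | intermediate
11 | 3,5-bis(methoxymethoxy)-2-(trimethylsilyl)phenyl N,N-diethylcarbamate | CCN(CC)C(=O)Oc1cc(OCOC)cc(OCOC)c1[Si](C)(C)C | intermediate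
12 | 3,5-bis(methoxymethoxy)-2-(trimethylsilyl)phenol | COCOc1cc(O)c([Si](C)(C)C)c(OCOC)c1 | intermediate
13 | [3,5-bis(methoxymethoxy)-2-(trimethylsilyl)phenoxy]tri(propan-2-yl)silane | COCOc1cc(O[Si](C(C)C)(C(C)C)C(C)C)c([Si](C)(C)C)c(OCOC)c1 | intermediate
14 | [2,6-bis(methoxymethoxy)-4-(triisopropylsilyloxy)-3-(trimethylsilyl)phenyl]lithium | COCOc1cc(O[Si](C(C)C)(C(C)C)C(C)C)c([Si](C)(C)C)c(OCOC)c1[Li] | intermediate
15 | [2,6-bis(methoxymethoxy)-4-(triisopropylsilyloxy)-3-(trimethylsilyl)phenyl]zinc chloride | COCOc1cc(O[Si](C(C)C)(C(C)C)C(C)C)c([Si](C)(C)C)c(OCOC)c1[Zn]Cl | intermediate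
16 | 5,7-bis(benzyloxy)-8-[2,6-bis(methoxymethoxy)-4-(triisopropylsilyloxy)-3-(trimethylsilyl)phenyl]-2-(4-methoxyphenyl)-4H-chromen-4-one | COc1ccc(-c2cc(=O)c3c(OCc4ccccc4)cc(OCc4ccccc4)c(-c4c(OCOC)cc(O[Si](C(C)C)(C(C)C)C(C)C)c([Si](C)(C)C)c4OCOC)c3o2)cc1 | intermediate
17 | 5,7-bis(benzyloxy)-8-[4-hydroxy-2,6-bis(methoxymethoxy)-3-(trimethylsilyl)phenyl]-2-(4-methoxyphenyl)-4H-chromen-4-one | COc1ccc(-c2cc(=O)c3c(OCc4ccccc4)cc(OCc4ccccc4)c(-c4c(OCOC)cc(O)c([Si](C)(C)C)c4OCOC)c3o2)cc1 | intermediate
18 | 4-[5,7-bis(benzyloxy)-2-(4-methoxyphenyl)-4-oxo-4H-chromen-8-yl]-3,5-bis(methoxymethoxy)-2-(trimethylsilyl)phenyl trifluoromethanesulfonate | COc1ccc(-c2cc(=O)c3c(OCc4ccccc4)cc(OCc4ccccc4)c(-c4c(OCOC)cc(OS(=O)(=O)C(F)(F)F)c([Si](C)(C)C)c4OCOC)c3o2)cc1 | intermediate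
19 | 3-(4-methoxyphenyl)propiolic acid | COc1ccc(C#CC(=O)O)cc1 | starting material
20 | 5,7-bis(benzyloxy)-8-[2,6-bis(methoxymethoxy)-3,4-didehydrophenyl]-2-(4-methoxyphenyl)-4H-chromen-4-one (aryne) | COc1ccc(-c2cc(=O)c3c(OCc4ccccc4)cc(OCc4ccccc4)c(C4=C(OCOC)C#CC=C4OCOC)c3o2)cc1 | intermediate
21 | 1-{3-[5,7-bis(benzyloxy)-2-(4-methoxyphenyl)-4-oxo-4H-chromen-8-yl]-6-hydroxy-2,4-bis(methoxymethoxy)phenyl}-3-(4-methoxyphenyl)prop-2-yn-1-one | COc1ccc(C#CC(=O)c2c(O)cc(OCOC)c(-c3c(OCc4ccccc4)cc(OCc4ccccc4)c4c(=O)cc(-c5ccc(OC)cc5)oc34)c2OCOC)cc1 | intermediate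
22 | 5'',7''-bis(benzyloxy)-5,7-bis(methoxymethoxy)-4',4'''-dimethoxy-6,8''-biflavone | COc1ccc(-c2cc(=O)c3c(OCOC)c(-c4c(OCc5ccccc5)cc(OCc5ccccc5)c5c(=O)cc(-c6ccc(OC)cc6)oc45)c(OCOC)cc3o2)cc1 | intermediate
23 | 5,7,5'',7''-tetrahydroxy-4',4'''-dimethoxy-6,8''-biflavone (CNP0226117.0) | COc1ccc(-c2cc(=O)c3c(O)c(-c4c(O)cc(O)c5c(=O)cc(-c6ccc(OC)cc6)oc45)c(O)cc3o2)cc1 | target

**Step count and risks**

Total step count: 14. Longest linear sequence: 10 steps (steps 5 to 14, from phloroglucinol); the iodoflavone branch (steps 1 to 4) joins at step 10.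

Steps most likely to fail:

1. Step 13. On this crowded biaryl the aryl anion at C4a may be protonated before the O-to-C acyl shift, so that O-arylation to the aryl ester replaces ketone formation; the propiolic acid may also decarboxylate at 125 °C. The fallback sets out from 17 and builds the pyranone by palladium-catalysed carbonylation instead of aryne chemistry. Ipso-iododesilylation of 17 with NIS in MeCN at 0 °C should give 5,7-bis(benzyloxy)-8-[4-hydroxy-3-iodo-2,6-bis(methoxymethoxy)phenyl]-2-(4-methoxyphenyl)-4H-chromen-4-one F1; the ring is symmetric apart from silicon, so only one iodophenol can result. Carbonylative Sonogashira coupling of this iodophenol with 4-ethynylanisole under CO (PdCl2(dppf), Et2NH, 120 °C) then forms ynone 21 in the flask and closes ring C, returning to the route at 22.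

2. Step 10. Transmetalation and reductive elimination at the tetra-ortho-substituted axis may be slow, so that protodezincation of 15 and hydrodeiodination of 6 outrun coupling. The fallback sets out from 13 and replaces the organozinc by an isolated boronic ester. Lithiation to 14 as in the route and quenching with 2-isopropoxy-4,4,5,5-tetramethyl-1,3,2-dioxaborolane should give 2-[2,6-bis(methoxymethoxy)-4-(triisopropylsilyloxy)-3-(trimethylsilyl)phenyl]-4,4,5,5-tetramethyl-1,3,2-dioxaborolane F2. Suzuki–Miyaura coupling of this ester with 6 (Pd(OAc)2, SPhos, K3PO4, toluene/water, 100 °C) returns to the route at 16.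

3. Step 7. Metalation may go to the wrong ring position (the carbon between the two MOM ethers), or the carbamoyl group may migrate by anionic ortho-Fries rearrangement. The fallback sets out from 8 and places silicon by halogenation and silyl migration instead of carbamate-directed metalation. Amine-catalysed ortho-bromination (NBS, i-Pr2NH cat., CH2Cl2, −78 °C) should give 2-bromo-3,5-bis(methoxymethoxy)phenol F3. O-silylation with hexamethyldisilazane (THF, reflux) gives [2-bromo-3,5-bis(methoxymethoxy)phenoxy]trimethylsilane F4. Treatment with n-BuLi in THF at −78 °C triggers bromine–lithium exchange and a 1,3 O-to-C silyl shift (retro-Brook), and work-up returns to the route at 12, passing by 9 to 11.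

**Further compounds**

F1 | step 13 | 5,7-bis(benzyloxy)-8-[4-hydroxy-3-iodo-2,6-bis(methoxymethoxy)phenyl]-2-(4-methoxyphenyl)-4H-chromen-4-one | COc1ccc(-c2cc(=O)c3c(OCc4ccccc4)cc(OCc4ccccc4)c(-c4c(OCOC)cc(O)c(I)c4OCOC)c3o2)cc1
F2 | step 10 | 2-[2,6-bis(methoxymethoxy)-4-(triisopropylsilyloxy)-3-(trimethylsilyl)phenyl]-4,4,5,5-tetramethyl-1,3,2-dioxaborolane | COCOc1cc(O[Si](C(C)C)(C(C)C)C(C)C)c([Si](C)(C)C)c(OCOC)c1B1OC(C)(C)C(C)(C)O1
F3 | step 7 | 2-bromo-3,5-bis(methoxymethoxy)phenol | COCOc1cc(O)c(Br)c(OCOC)c1
F4 | step 7 | [2-bromo-3,5-bis(methoxymethoxy)phenoxy]trimethylsilane | COCOc1cc(O[Si](C)(C)C)c(Br)c(OCOC)c1
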